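**Plan**

- Numbering follows the azulene name of the target: C3 carbinol, C3a ring-fusion CH, C4 ester carbon, C6 formyl-bearing carbon, C8a quaternary carbon. Retrosynthetic cuts: the C4–O ester, the C3–isopropyl bond, O/H across C3a–C4, then C8–C8a and C5–C6 of the seven-membered ring (formal [4+3]).
- Enabling feature: in the seven-membered ring the C6=C7 alkene (acceptor carbon on C6) and the C3a–C4 pair (H and O cis) flank the C5 methylene. The ring is therefore a hydrated cyclohepta-1,4-diene, the product type of a cis-divinylcyclopropane Cope shift whose new σ bond is C8–C8a.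
- Forward: the five-membered ring is bought as a bromoenone, masked as a ketal and vinylated. Rh-carbenoid cyclopropanation of the vinyl group and Cope ring expansion close the seven-membered ring. Hydroboration, ester reduction, ketal removal, isopropyl addition, allylic oxidation and esterification follow.
- Stereochemistry: C8a comes from the chiral dirhodium catalyst (cyclopropane, then boat Cope). C3a and C4 come from syn hydroboration anti to the C8a methyl. C3 comes from isopropyl addition to the ketone anti to the C3a–C4 bond and the methyl.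
- Helpers: the temporary cyclopropane (consumed in the same flask), the ester (carbenoid acceptor, later the aldehyde) and the ketal (masks the C3 ketone until the isopropyl group is added).

Key step: step 4

Remark: Rh2(S-DOSP)4 is assumed to deliver the carbenoid to the Si face of the vinyl CH of the diene, by analogy with the sense of induction recalled for the S catalyst with monosubstituted alkenes; this sense is not verified here.

**Step 1**
Reactants: 1 2-bromo-3-methylcyclopent-2-en-1-one
Product: 2 6-bromo-7-methyl-1,4-dioxaspiro[4.4]non-6-ene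
Conditions: ethylene glycol, p-TsOH·H2O (cat.), benzene, reflux, Dean–Stark
Reagents that add atoms: ethylene glycol (OCCO)
Why: Acid-catalysed ketalisation with azeotropic water removal masks the future C3 ketone and makes the vinyl bromide electron-neutral; the bromine-substituted double bond should stay in place as with related 2-bromoenones, and no stereocenter is formed.

**Step 2**
Reactants: 2 6-bromo-7-methyl-1,4-dioxaspiro[4.4]non-6-ene
Product: 3 6-ethenyl-7-methyl-1,4-dioxaspiro[4.4]non-6-ene
Conditions: tributyl(ethenyl)stannane, Pd(PPh3)4 (5 mol%), toluene, 100 °C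
Reagents that add atoms: tributyl(ethenyl)stannane (C=C[Sn](CCCC)(CCCC)CCCC)
Why: Stille cross-coupling of the alkenyl bromide under zerovalent palladium catalysis should give the 1,3-diene under neutral conditions that keep the acid-labile allylic ketal; no stereocenter is formed.

**Step 3**
Reactants: 4 methyl but-3-enoate
Product: 5 methyl 2-diazobut-3-enoate
Conditions: 4-acetamidobenzenesulfonyl azide, DBU, MeCN, 0 °C; cold pentane extraction, used at once
Reagents that add atoms: 4-acetamidobenzenesulfonyl azide (CC(=O)Nc1ccc(cc1)S(=O)(=O)N=[N+]=[N-])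
Why: Regitz diazo transfer to the methylene that is both allylic and α to the ester should give the vinyldiazoacetate, which is kept cold and used directly because it cyclises to a pyrazole on standing.

**Step 4**
Reactants: 3 6-ethenyl-7-methyl-1,4-dioxaspiro[4.4]non-6-ene, 5 methyl 2-diazobut-3-enoate
Product: 7 methyl (8aR)-3,3-(ethane-1,2-diyldioxy)-8a-methyl-1,2,3,5,8,8a-hexahydroazulene-6-carboxylate, via cis-divinylcyclopropane 6 (not isolated)
Conditions: Rh2(S-DOSP)4 (1 mol%), pentane, −78 °C, slow addition of 5 (2 equiv), then 23 °C; then toluene, 90 °C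
Reagents that add atoms: none
Why: The dirhodium carboxylate converts 5 into a donor/acceptor vinylcarbenoid that cyclopropanates the only accessible alkene of 3, the terminal vinyl group, with the carbenoid vinyl cis to the cyclopentenyl group (6); on warming, 6 undergoes a [3,3]-sigmatropic Cope shift through the obligatory boat transition state, breaking the cyclopropane bond between the future C4 and C6 and forming the C8–C8a bond. The closest known reaction type is the tandem cyclopropanation/Cope rearrangement, the formal [4+3] cycloaddition of vinylcarbenoids with dienes. The seven-membered ring closes by ring expansion of the three-membered ring inside a six-atom pericyclic array (3 to 7), driven by release of cyclopropane strain. The new quaternary stereocenter C8a is controlled by the configuration of the cyclopropane carbon bearing the cyclopentenyl group, because the boat geometry lets the vinyl terminus reach only one face of C8a; that carbon is set by the chiral catalyst, whose S form is chosen to attack the Si face of the vinyl CH. The step needs site selectivity (secured by the hindered tetrasubstituted ring alkene), cis diastereoselectivity (intrinsic to donor/acceptor carbenoids) and enantioface selectivity (catalyst, hydrocarbon solvent, low temperature); the methyl group cis to the cyclopropane on the ring alkene should slow the Cope step, hence the heating.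

**Step 5**
Reactants: 7 methyl (8aR)-3,3-(ethane-1,2-diyldioxy)-8a-methyl-1,2,3,5,8,8a-hexahydroazulene-6-carboxylate
Product: 9 methyl (3aS,4S,8aR)-3,3-(ethane-1,2-diyldioxy)-4-hydroxy-8a-methyl-1,2,3,3a,4,5,8,8a-octahydroazulene-6-carboxylate, via C4 alkylborane 8 (not isolated)
Conditions: BH3·THF (2 equiv), THF, 0 → 23 °C; then NaBO3·4H2O, H2O, 23 °C
Reagents that add atoms: borane–tetrahydrofuran ([BH3-][O+]1CCCC1; boron of 8), sodium perborate tetrahydrate (O.O.O.O.[Na+].[O-]OB=O; hydroxyl oxygen of 9)
Why: Hydroboration–oxidation should place boron on the less substituted C4 and hydrogen on C3a of the trisubstituted alkene (the enoate alkene is electron-poor and slower), syn and from the face opposite the C8a methyl, which in the twist form of the cyclohepta-1,4-diene is also the face not covered by C6, so that H-3a and 4-OH are cis to each other and trans to the methyl after oxidation with retention.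

**Step 6**
Reactants: 9 methyl (3aS,4S,8aR)-3,3-(ethane-1,2-diyldioxy)-4-hydroxy-8a-methyl-1,2,3,3a,4,5,8,8a-octahydroazulene-6-carboxylate
Product: 10 (3aS,4S,8aR)-3,3-(ethane-1,2-diyldioxy)-6-(hydroxymethyl)-8a-methyl-1,2,3,3a,4,5,8,8a-octahydroazulen-4-ol
Conditions: i-Bu2AlH (3.5 equiv), CH2Cl2, −78 °C; Rochelle salt work-up
Reagents that add atoms: none
Why: 1,2-Reduction of the α,β-unsaturated ester with diisobutylaluminium hydride should give the allylic alcohol while the ketal still masks the ketone; no stereocenter is touched.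

**Step 7**
Reactants: 10 (3aS,4S,8aR)-3,3-(ethane-1,2-diyldioxy)-6-(hydroxymethyl)-8a-methyl-1,2,3,3a,4,5,8,8a-octahydroazulen-4-ol
Product: 11 (3aS,4S,8aR)-4-hydroxy-6-(hydroxymethyl)-8a-methyl-1,2,3,3a,4,5,8,8a-octahydroazulen-3-one
Conditions: PPTS (0.2 equiv), acetone/H2O (9:1), 40 °C
Reagents that add atoms: water (O)
Why: Mild acid-catalysed ketal hydrolysis should release the cyclopentanone; the weak pyridinium acid is chosen so that the β-hydroxy ketone neither dehydrates nor epimerises at C3a.

**Step 8**
Reactants: 11 (3aS,4S,8aR)-4-hydroxy-6-(hydroxymethyl)-8a-methyl-1,2,3,3a,4,5,8,8a-octahydroazulen-3-one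
Product: 12 (3R,3aS,4S,8aR)-6-(hydroxymethyl)-8a-methyl-3-(propan-2-yl)-1,2,3,3a,4,5,8,8a-octahydroazulene-3,4-diol
Conditions: i-PrMgCl (6 equiv), CeCl3 (6 equiv, dried), THF, −78 → 0 °C
Reagents that add atoms: isopropylmagnesium chloride (CC(C)[Mg]Cl)
Why: Organocerium (Imamoto) 1,2-addition, which suppresses enolisation and β-hydride reduction, should attack the cyclopentanone from the face cis to H-3a, opposite the C3a–C4 bond and the angular methyl, setting C3 with its hydroxyl cis to the methyl; the two hydroxyls are carried as alkoxides.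

**Step 9**
Reactants: 12 (3R,3aS,4S,8aR)-6-(hydroxymethyl)-8a-methyl-3-(propan-2-yl)-1,2,3,3a,4,5,8,8a-octahydroazulene-3,4-diol
Product: 13 (3R,3aS,4S,8aR)-3,4-dihydroxy-8a-methyl-3-(propan-2-yl)-1,2,3,3a,4,5,8,8a-octahydroazulene-6-carbaldehyde
Conditions: MnO2 (activated, 15 equiv), CH2Cl2, 23 °C
Reagents that add atoms: none
Why: MnO2 allylic oxidation should convert only the primary allylic alcohol into the enal, leaving the secondary homoallylic and the tertiary alcohol untouched.

**Step 10**
Reactants: 14 4-hydroxybenzoic acid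
Product: 16 4-[(tert-butyldimethylsilyl)oxy]benzoic acid, via bis-silyl derivative 15 (not isolated)
Conditions: TBSCl (2.3 equiv), imidazole, DMF, 23 °C; then AcOH/THF/H2O (3:1:1), 23 °C
Reagents that add atoms: tert-butyldimethylsilyl chloride (CC(C)(C)[Si](C)(C)Cl)
Why: Exhaustive silylation followed by selective hydrolysis of the labile silyl ester should leave the phenol protected for the esterification.

**Step 11**
Reactants: 13 (3R,3aS,4S,8aR)-3,4-dihydroxy-8a-methyl-3-(propan-2-yl)-1,2,3,3a,4,5,8,8a-octahydroazulene-6-carbaldehyde, 16 4-[(tert-butyldimethylsilyl)oxy]benzoic acid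
Product: 17 (3R,3aS,4S,8aR)-6-formyl-3-hydroxy-8a-methyl-3-(propan-2-yl)-1,2,3,3a,4,5,8,8a-octahydroazulen-4-yl 4-[(tert-butyldimethylsilyl)oxy]benzoate
Conditions: DCC (1.5 equiv), DMAP (0.5 equiv), CH2Cl2, 23 °C
Reagents that add atoms: none
Why: Steglich esterification should acylate the secondary C4 hydroxyl only, since the tertiary C3 hydroxyl is too hindered and the enal is inert.

**Step 12**
Reactants: 17 (3R,3aS,4S,8aR)-6-formyl-3-hydroxy-8a-methyl-3-(propan-2-yl)-1,2,3,3a,4,5,8,8a-octahydroazulen-4-yl 4-[(tert-butyldimethylsilyl)oxy]benzoate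
Product: 18 (3R,3aS,4S,8aR)-6-formyl-3-hydroxy-8a-methyl-3-(propan-2-yl)-1,2,3,3a,4,5,8,8a-octahydroazulen-4-yl 4-hydroxybenzoate
Conditions: TBAF (1.1 equiv), AcOH (1.1 equiv), THF, 0 °C
Reagents that add atoms: none
Why: Buffered fluoride desilylation should cleave the aryl silyl ether without touching the benzoate ester or the enal.

**Compound list**

1 | 2-bromo-3-methylcyclopent-2-en-1-one | CC1=C(Br)C(=O)CC1 | starting material
2 | 6-bromo-7-methyl-1,4-dioxaspiro[4.4]non-6-ene | CC1=C(Br)C2(CC1)OCCO2 | intermediate
3 | 6-ethenyl-7-methyl-1,4-dioxaspiro[4.4]non-6-ene | CC1=C(C=C)C2(CC1)OCCO2 | intermediate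
4 | methyl but-3-enoate | C=CCC(=O)OC | starting material
5 | methyl 2-diazobut-3-enoate | C=CC(=[N+]=[N-])C(=O)OC | intermediate
6 | methyl (1S,2S)-1-ethenyl-2-(7-methyl-1,4-dioxaspiro[4.4]non-6-en-6-yl)cyclopropane-1-carboxylate (cis-divinylcyclopropane) | C=C[C@@]1(C(=O)OC)C[C@H]1C2=C(C)CCC23OCCO3 | intermediate
7 | methyl (8aR)-3,3-(ethane-1,2-diyldioxy)-8a-methyl-1,2,3,5,8,8a-hexahydroazulene-6-carboxylate | O1CCOC12CC[C@]3(C)CC=C(C(=O)OC)CC=C23 | intermediate
8 | methyl 4-boranyl-3,3-(ethane-1,2-diyldioxy)-8a-methyl-1,2,3,3a,4,5,8,8a-octahydroazulene-6-carboxylate, boron and H-3a cis, both trans to the 8a-methyl | O1CCOC12CC[C@]3(C)CC=C(C(=O)OC)C[C@H](B)[C@@H]23 | intermediate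
9 | methyl (3aS,4S,8aR)-3,3-(ethane-1,2-diyldioxy)-4-hydroxy-8a-methyl-1,2,3,3a,4,5,8,8a-octahydroazulene-6-carboxylate | O1CCOC12CC[C@]3(C)CC=C(C(=O)OC)C[C@H](O)[C@@H]23 | intermediate
10 | (3aS,4S,8aR)-3,3-(ethane-1,2-diyldioxy)-6-(hydroxymethyl)-8a-methyl-1,2,3,3a,4,5,8,8a-octahydroazulen-4-ol | O1CCOC12CC[C@]3(C)CC=C(CO)C[C@H](O)[C@@H]23 | intermediate
11 | (3aS,4S,8aR)-4-hydroxy-6-(hydroxymethyl)-8a-methyl-1,2,3,3a,4,5,8,8a-octahydroazulen-3-one | O=C1CC[C@]2(C)CC=C(CO)C[C@H](O)[C@H]21 | intermediate
12 | (3R,3aS,4S,8aR)-6-(hydroxymethyl)-8a-methyl-3-(propan-2-yl)-1,2,3,3a,4,5,8,8a-octahydroazulene-3,4-diol | CC(C)[C@]1(O)CC[C@]2(C)CC=C(CO)C[C@H](O)[C@H]21 | intermediate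
13 | (3R,3aS,4S,8aR)-3,4-dihydroxy-8a-methyl-3-(propan-2-yl)-1,2,3,3a,4,5,8,8a-octahydroazulene-6-carbaldehyde | CC(C)[C@]1(O)CC[C@]2(C)CC=C(C=O)C[C@H](O)[C@H]21 | intermediate
14 | 4-hydroxybenzoic acid | O=C(O)c1ccc(O)cc1 | starting material
15 | tert-butyldimethylsilyl 4-[(tert-butyldimethylsilyl)oxy]benzoate | CC(C)(C)[Si](C)(C)OC(=O)c1ccc(O[Si](C)(C)C(C)(C)C)cc1 | intermediate
16 | 4-[(tert-butyldimethylsilyl)oxy]benzoic acid | CC(C)(C)[Si](C)(C)Oc1ccc(cc1)C(=O)O | intermediate
17 | (3R,3aS,4S,8aR)-6-formyl-3-hydroxy-8a-methyl-3-(propan-2-yl)-1,2,3,3a,4,5,8,8a-octahydroazulen-4-yl 4-[(tert-butyldimethylsilyl)oxy]benzoate | CC(C)[C@]1(O)CC[C@]2(C)CC=C(C=O)C[C@H](OC(=O)c3ccc(O[Si](C)(C)C(C)(C)C)cc3)[C@H]21 | intermediate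
18 | (3R,3aS,4S,8aR)-6-formyl-3-hydroxy-8a-methyl-3-(propan-2-yl)-1,2,3,3a,4,5,8,8a-octahydroazulen-4-yl 4-hydroxybenzoate | CC(C)[C@]1(O)CC[C@]2(C)CC=C(C=O)C[C@H](OC(=O)c3ccc(O)cc3)[C@H]21 | target

**Step count**

Total: 12 steps. Longest linear sequence: 10 steps (1, 2, 4, 5, 6, 7, 8, 9, 11, 12, from compound 1).

**Steps most likely to fail**

Step 4. The catalyst may discriminate the two faces of the hindered vinyl group incompletely; if the sense of induction proves opposite to the one assumed, the R catalyst is used instead. The fallback replaces asymmetric catalysis by resolution. It sets out from 9 of insufficient enantiomeric purity (made through steps 4 and 5, if need be with achiral Rh2(OPiv)4). DCC/DMAP esterification of the C4 hydroxyl with (2S)-2-methoxy-2-phenylacetic acid gives two diastereomeric esters. The ester of the required enantiomer, methyl (3aS,4S,8aR)-3,3-(ethane-1,2-diyldioxy)-4-{[(2S)-2-methoxy-2-phenylacetyl]oxy}-8a-methyl-1,2,3,3a,4,5,8,8a-octahydroazulene-6-carboxylate F1, is separated by chromatography or crystallisation. K2CO3 in methanol then cleaves it and returns the route at 9.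

Step 5. Borane may add with poor facial selectivity (attack on the methyl-bearing face gives the cis-fused epimer), or the enoate may be hydroborated in competition. The fallback introduces the C4 oxygen by conjugate chemistry and leaves C3a open to equilibration. It sets out from 7. PPTS in wet acetone removes the ketal to give the dienone methyl (8aR)-8a-methyl-3-oxo-1,2,3,5,8,8a-hexahydroazulene-6-carboxylate F2. Nucleophilic epoxidation of the more electrophilic enone (t-BuOOH, DBU, CH2Cl2), from the face away from the angular methyl, should give the epoxy ketone methyl (8aR)-3a,4-epoxy-8a-methyl-3-oxo-1,2,3,3a,4,5,8,8a-octahydroazulene-6-carboxylate with the epoxide oxygen trans to the 8a-methyl F3. SmI2 in THF/MeOH at −78 °C cleaves the C3a–O bond to the β-hydroxy ketone methyl (3aS,4S,8aR)-4-hydroxy-8a-methyl-3-oxo-1,2,3,3a,4,5,8,8a-octahydroazulene-6-carboxylate F4, whose C3a centre, α to the ketone, is set on protonation and can be equilibrated. i-PrMgCl/CeCl3 at −78 °C adds to the ketone to give methyl (3R,3aS,4S,8aR)-3,4-dihydroxy-8a-methyl-3-(propan-2-yl)-1,2,3,3a,4,5,8,8a-octahydroazulene-6-carboxylate F5. Reduction with i-Bu2AlH returns the route at 12.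

Step 8. The secondary organometallic may enolise or reduce the ketone by β-hydride transfer, and the β-alkoxide may open by retro-aldol cleavage. The fallback brings in the three carbons as an alkenyl nucleophile that cannot transfer hydride. It sets out from 11. 2-Propenylmagnesium bromide with CeCl3 in THF at −78 °C should give (3aS,4S,8aR)-6-(hydroxymethyl)-8a-methyl-3-(prop-1-en-2-yl)-1,2,3,3a,4,5,8,8a-octahydroazulene-3,4-diol with the 3-hydroxyl cis to the 8a-methyl F6. Selective hydrogenation of the 1,1-disubstituted alkene with H2 and RhCl(PPh3)3 in benzene, which should leave the trisubstituted ring alkene, returns the route at 12.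

**Further compounds**

F1 | step 4 | methyl (3aS,4S,8aR)-3,3-(ethane-1,2-diyldioxy)-4-{[(2S)-2-methoxy-2-phenylacetyl]oxy}-8a-methyl-1,2,3,3a,4,5,8,8a-octahydroazulene-6-carboxylate | O1CCOC12CC[C@]3(C)CC=C(C(=O)OC)C[C@H](OC(=O)[C@@H](OC)c4ccccc4)[C@@H]23
F2 | step 5 | methyl (8aR)-8a-methyl-3-oxo-1,2,3,5,8,8a-hexahydroazulene-6-carboxylate | O=C1CC[C@]2(C)CC=C(C(=O)OC)CC=C12
F3 | step 5 | methyl (8aR)-3a,4-epoxy-8a-methyl-3-oxo-1,2,3,3a,4,5,8,8a-octahydroazulene-6-carboxylate, epoxide oxygen trans to the 8a-methyl | O=C1CC[C@]2(C)CC=C(C(=O)OC)C[C@@H]3O[C@]123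
F4 | step 5 | methyl (3aS,4S,8aR)-4-hydroxy-8a-methyl-3-oxo-1,2,3,3a,4,5,8,8a-octahydroazulene-6-carboxylate | O=C1CC[C@]2(C)CC=C(C(=O)OC)C[C@H](O)[C@H]21
F5 | step 5 | methyl (3R,3aS,4S,8aR)-3,4-dihydroxy-8a-methyl-3-(propan-2-yl)-1,2,3,3a,4,5,8,8a-octahydroazulene-6-carboxylate | CC(C)[C@]1(O)CC[C@]2(C)CC=C(C(=O)OC)C[C@H](O)[C@H]21
F6 | step 8 | (3aS,4S,8aR)-6-(hydroxymethyl)-8a-methyl-3-(prop-1-en-2-yl)-1,2,3,3a,4,5,8,8a-octahydroazulene-3,4-diol, 3-hydroxyl cis to the 8a-methyl | CC(=C)[C@]1(O)CC[C@]2(C)CC=C(CO)C[C@H](O)[C@H]21
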